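## The problem

Prostaglandin F1alpha (22) has one carbocycle, the cyclopentane C8–C9–C10–C11–C12. It carries a saturated seven-carbon acid chain on C8, an (E)-allylic alcohol chain on C12 and secondary hydroxyl groups on C9 and C11, so a synthesis must close one ring and attach or carry two chains. Four of the five stereocentres sit on the ring in the order C9, C8, C12, C11: the chains are trans, the C11 hydroxyl is trans to the C12 chain, and the C9 hydroxyl is cis to the C8 chain and to the C11 hydroxyl. C8 and C12 can be set together and can then pass information outwards (C12 to C11, C8 to C9), but C15 lies beyond the C13=C14 double bond and needs reagent control. The two ring oxygens are 1,3 through C10 but 1,4 through the C8–C12 bond, so that bond joins carbons of like polarity and cannot come from a simple aldol reaction or enolate alkylation. The sensitive points are the beta-oxygenated carbonyl stages (a C9 ketone or C13 aldehyde with oxygen on C11 eliminates easily), the epimerisable centres C8 and C12 while carbonyl groups flank them, the acid-labile allylic C15 alcohol, and the carboxyl group, which must travel as an ester. The enabling feature is the segment C9 (carbonyl level), C10 (bare methylene), C11 (carbinol): a C9 formyl group and a C10=C11 enol ether already hold every atom of it, and adding the formyl C–H across the enol ether forms C9–C10 and C11–H at once with the C11 oxygen in place. Because the acid chain is saturated, it needs no late olefination and can be present from the start as the half-ester 3.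

## Retrosynthesis

**Deprotection and C15.** Acid 22 is traced to its methyl ester 21 and this to the 9,11-bis(silyl ether) 20; no skeletal bond is cut. The C15 carbinol of 20 is taken back to enone 19. This is preferred to importing C15 as a preformed centre, because the enone comes in one step from a C13 aldehyde and a catalyst-controlled 1,2-reduction is the usual answer to a centre the ring cannot reach. The forward reduction must tell apart the two faces of an acyclic enone.

**C13=C14.** Cutting the double bond of 19 gives aldehyde 17 and phosphonate 18 and removes seven carbons at once. The neighbouring cut C12–C13 would need a ring enone as acceptor, which this route never passes through. The lower chain cannot be carried earlier, because its olefin would stand in a 4-pentenal relationship to the C9 aldehyde of 12 and would compete in the ring closure. The forward olefination must be (E)-selective and mild enough to spare the beta-silyloxy group on C11.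

**Functional-group moves on the ring.** Aldehyde 17 comes from primary alcohol 16, this from benzyl ether 15, this from alcohol 14 by silylation, and the C9 carbinol of 14 from ketone 13. A benzyl ether is chosen for C13 because it survives enolate, zirconium, rhodium and borohydride chemistry and leaves by hydrogenolysis at a stage with no olefin. The forward reduction must deliver hydride to C9 from the face opposite the C8 chain.

**C9–C10 (key cut).** Ketone 13 is opened at C9–C10 and the C11 hydrogen is returned to C9, giving aldehyde 12.
- Cutting C10–C11 instead would be an aldol closure of the 5-(enolendo) type.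
- Cutting C8–C12 in the ring would discard the bond whose two centres are easiest to set in an open chain.
- The remaining ring bonds suggest no reaction.
- Precursor 12 is acyclic with only two stereocentres.

The forward step is a rhodium-catalysed intramolecular hydroacylation that must place hydrogen on one face of C11 and must outrun decarbonylation.

**Unmasking 12.** The aldehyde of 12 cannot coexist with the base that makes the enol ether, so C9 is carried as the N-methoxy-N-methyl amide 11 and reduced last. Enol ether 11 comes from methyl ketone 9 by kinetic enolisation, and 9 from terminal olefin 8 by Wacker oxidation. No skeletal bond is cut, but the labile 12 becomes the robust 8. The forward steps ask for regioselective enolisation at C10 and an amide reduction that spares the methyl ester.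

**C8–C12.** Amide 8 comes from acid 6, and 6 is cut at C8–C12 by a retro-Ireland–Claisen step to allylic ester 4. The sigmatropic cut solves the like-polarity problem: the allylic carbon becomes C10 and the new terminal olefin is the latent C11 carbonyl. Both stereocentres follow from enolate and olefin geometry in a chair, and 4 has no stereocentre at all. The forward reaction needs an E(O) enolate on a (Z)-olefin for the 8,12-syn acid, a chiral boron reagent for the absolute sense, and must tolerate the second ester.

**Fragments.** Ester 4 is cut at the ester C–O bond into alcohol 2 and half-ester 3; 2 is the monobenzyl ether of diol 1. Compounds 1, 3 and 18 are purchased.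

## Roads not taken

**Alternative 1:** The ring is cut at C8–C9 and C11=C12 of a bicyclic enal. Forward, two molecules of succinaldehyde (A1) undergo a proline-catalysed intermolecular aldol reaction and an amine-salt-promoted intramolecular aldol condensation, while O9 closes onto C6, giving the cis-fused enal lactol A2.
- Merits: the absolute configuration comes from a cheap organocatalyst and the ring with C8 and C9 set is reached in one operation. The later operations (copper-mediated addition of the lower chain to the enal, cleavage of the resulting enol ether to the C11 ketone, reduction, olefination of the lactol) are known reaction types. The route would be roughly half as long as the one proposed here.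
- Weak points for 22: A1 oligomerises readily, so the dimerisation should be low-yielding. The lactol is designed for a Wittig reaction that leaves a C5=C6 double bond, which 22 lacks, so a hydrogenation selective for C5=C6 over the C13=C14 allylic alcohol must be added. The enol ether cleavage must also spare the lower-chain olefin.
- Comparison: in step count and precedent this road is clearly better. The chosen plan sets against it that the saturated upper chain is complete from step 2, that no olefin has to be differentiated, and that its key step tests a ring closure not yet available.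

**Alternative 2:** The cut is the biosynthetic one: O–C11, O–C9, C8–C12 and O–C15 are all formed from the all-cis trienoic acid A3 (dihomo-gamma-linolenic acid). Forward, prostaglandin H synthase and two molecules of O2 give the endoperoxide hydroperoxide A4, which a mild reductant such as SnCl2 would take to 22.
- Merits: two operations, all five stereocentres set by the enzyme, no protecting groups.
- Weak points: the enzyme is a membrane protein that inactivates itself during turnover and works only in dilute aqueous medium. A4 rearranges quickly to ketol products, so it must be reduced as it forms. The substrate A3 is itself a fermentation product.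
- Comparison: this is the shortest conceivable road and better in step count and stereocontrol. The chosen plan sets against it that it is purely chemical, runs in ordinary glassware at preparative concentration, and allows either chain to be varied.

**Alternative 3:** The cuts are C7–C8 and C12–C13. Forward, Bu3SnH generates the C7 radical of iodoacetal A5, which adds to C8 in a 5-exo closure of the tetrahydrofuran acetal; the C12 radical is then trapped by silyl enone A6 on the face opposite the new ring, giving alpha-silyl ketone A7.
- Merits: two C–C bonds and the trans C8/C12 relationship come in one step, relayed from C9 and C11, and the radical cascade is a known reaction type.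
- Weak points for 22: stoichiometric tin and a large excess of A6 are needed. A7 must still be turned into the enone and reduced at C15 as in the chosen plan. Completing the upper chain from the lactol again leaves a C5=C6 olefin that 22 does not have.
- Comparison: ring stereocontrol here is substrate-based and more certain than an untested hydroacylation, and the length is similar. The chosen plan sets against it a catalytic, tin-free ring closure and an upper chain that needs no olefination and no selective hydrogenation.

Key step: step 8

Assumption: the antipode written for the chiral reagent in step 3, the (S,S)-bromoborane, is a working assignment; both this reagent and the BINAP of step 8 exist in either hand, and the hand that gives 6 as the (2R,3S) acid and 13 as the 11,12-trans ketone is the one to use.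

## Route

Step 1
Reactants: 1 (Z)-but-2-ene-1,4-diol
Product: 2 (Z)-4-(benzyloxy)but-2-en-1-ol
Conditions: Ag2O (1.5 equiv), BnBr (1.1 equiv), CH2Cl2, rt
Reagents that add atoms: benzyl bromide, BrCc1ccccc1
Why: Silver-oxide-mediated Williamson etherification; coordination of silver to the symmetrical diol should favour mono-benzylation, and the (Z)-olefin is not touched.

Step 2
Reactants: 2 (Z)-4-(benzyloxy)but-2-en-1-ol; 3 monomethyl azelate
Product: 4 1-[(2Z)-4-(benzyloxy)but-2-en-1-yl] 9-methyl nonanedioate
Conditions: DCC, DMAP (cat.), CH2Cl2, 0 °C to rt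
Reagents that add atoms: none
Why: Steglich esterification of the free carboxyl group of 3 with the primary allylic alcohol under neutral conditions that leave the methyl ester and the olefin geometry alone.

Step 3
Reactants: 4 1-[(2Z)-4-(benzyloxy)but-2-en-1-yl] 9-methyl nonanedioate
Product: 6 (2R,3S)-3-[(benzyloxy)methyl]-2-(7-methoxy-7-oxoheptyl)pent-4-enoic acid, via bis(boron enolate) 5 (not isolated)
Conditions: (4S,5S)-2-bromo-1,3-bis{[3,5-bis(trifluoromethyl)phenyl]sulfonyl}-4,5-diphenyl-1,3,2-diazaborolidine (2.4 equiv), Et3N (2.6 equiv), toluene–hexane, −78 °C; then −20 to 4 °C; aqueous work-up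
Reagents that add atoms: none
Why: Enantioselective Ireland–Claisen rearrangement through chiral boron ketene acetals; soft enolisation with Et3N in the non-polar medium should give the E(O) enolate, whose chair with the (Z)-olefin places both substituents axial and leads to the 8,12-syn acid, while the diazaborolidine selects the enolate face and so the (2R,3S) antipode. The methyl ester is enolised as well (hence two equivalents of reagent) but has no allyl partner and returns unchanged on hydrolysis.

Step 4
Reactants: 6 (2R,3S)-3-[(benzyloxy)methyl]-2-(7-methoxy-7-oxoheptyl)pent-4-enoic acid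
Product: 8 methyl (8R,9S)-9-[(benzyloxy)methyl]-8-[methoxy(methyl)carbamoyl]undec-10-enoate, via acyl imidazole 7 (not isolated)
Conditions: CDI, CH2Cl2, rt; then MeNH(OMe)·HCl, rt
Reagents that add atoms: N,O-dimethylhydroxylamine hydrochloride, CNOC.Cl
Why: Amide formation through the acyl imidazole; it precedes the Wacker step so that a free acid cannot lactonise onto the palladium-activated olefin, and the N-methoxy-N-methyl amide withstands the later enolisation and stops at the aldehyde on reduction.

Step 5
Reactants: 8 methyl (8R,9S)-9-[(benzyloxy)methyl]-8-[methoxy(methyl)carbamoyl]undec-10-enoate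
Product: 9 methyl (8R,9S)-9-[(benzyloxy)methyl]-8-[methoxy(methyl)carbamoyl]-10-oxoundecanoate
Conditions: PdCl2 (10 mol %), CuCl (30 mol %), O2 (1 atm), DMF–H2O 7:1, rt
Reagents that add atoms: water, O
Why: Wacker–Tsuji oxidation; Markovnikov hydroxypalladation of the monosubstituted olefin by divalent palladium gives the methyl ketone (C11 carbonyl, C10 methyl), the standard sequel to an ester-enolate Claisen rearrangement for 1,4-dicarbonyl compounds.

Step 6
Reactants: 9 methyl (8R,9S)-9-[(benzyloxy)methyl]-8-[methoxy(methyl)carbamoyl]-10-oxoundecanoate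
Product: 11 methyl (8R,9S)-9-[(benzyloxy)methyl]-10-[(tert-butyldimethylsilyl)oxy]-8-[methoxy(methyl)carbamoyl]undec-10-enoate, via lithium enolate 10 (not isolated)
Conditions: LiN(SiMe3)2 (1.05 equiv), THF, −78 °C; then TBSOTf, −78 °C; cold aq. NaHCO3
Reagents that add atoms: tert-butyldimethylsilyl triflate, CC(C)(C)[Si](C)(C)OS(=O)(=O)C(F)(F)F
Why: Kinetic enolisation and O-silylation; the bulky amide base should deprotonate the unhindered C10 methyl group much faster than the C12 methine, the amide alpha-position or the ester, so the terminal enol ether forms and C12 with its beta-benzyloxy group is not disturbed.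

Step 7
Reactants: 11 methyl (8R,9S)-9-[(benzyloxy)methyl]-10-[(tert-butyldimethylsilyl)oxy]-8-[methoxy(methyl)carbamoyl]undec-10-enoate
Product: 12 methyl (8R,9S)-9-[(benzyloxy)methyl]-10-[(tert-butyldimethylsilyl)oxy]-8-formylundec-10-enoate
Conditions: Cp2Zr(H)Cl (1.5 equiv), THF, rt, short contact time; filtration through Et3N-deactivated silica
Reagents that add atoms: none
Why: Chemoselective amide-to-aldehyde reduction; the zirconium hydride adds to the N-methoxy-N-methyl amide to give a zirconated hemiaminal that releases the aldehyde on work-up, whereas methyl esters are inert and the hindered 1,1-disubstituted enol ether should hydrozirconate far more slowly. The neutral medium protects C8 from epimerisation, and 12 is used at once.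

Step 8
Reactants: 12 methyl (8R,9S)-9-[(benzyloxy)methyl]-10-[(tert-butyldimethylsilyl)oxy]-8-formylundec-10-enoate
Product: 13 methyl 7-[(1R,2S,3R)-2-[(benzyloxy)methyl]-3-[(tert-butyldimethylsilyl)oxy]-5-oxocyclopentyl]heptanoate
Conditions: [Rh(BINAP)]BF4 (5 mol %, matched enantiomer, from [Rh(nbd)(BINAP)]BF4 and H2; BINAP = 2,2'-bis(diphenylphosphino)-1,1'-binaphthyl, nbd = norbornadiene), degassed CH2Cl2, rt
Reagents that add atoms: none
Why: Proposed new method: monovalent rhodium should insert into the formyl C9–H bond of 12 to give an acyl hydride of trivalent rhodium; the C10=C11 silyl enol ether then binds, the hydride migrates to C11 with rhodium ending on the terminal carbon C10 in a six-membered acyl–alkyl rhodacycle, and reductive elimination forms C9–C10 and returns monovalent rhodium. The closest known reaction type is the cationic rhodium–diphosphine hydroacylation of 4-substituted pent-4-enals to 3-substituted cyclopentanones, established for alkyl, aryl, silyl and acyl groups on the olefin but not for a silyloxy group. The cyclopentanone closes in a formal 5-endo-trig mode (both olefinic carbons become ring atoms), which is possible because the C–C bond arises by reductive elimination from the six-membered metallacycle and not by direct attack on the olefin. The one new stereocentre, C11, is set by the face of the enol ether that receives the hydride: the chair rhodacycle with the C8 chain, the C12 benzyloxymethyl arm and the C11 silyloxy group all equatorial leads to the 11,12-trans ketone, and the BINAP antipode is chosen to reinforce this substrate preference. C8 and C12 are untouched as long as the aldehyde is not enolised, which the base-free medium secures. The regiochemistry of hydride transfer follows from the 1,1-disubstitution of the olefin, and the alternative five-membered metallacycle can only revert. Decarbonylation is held back by the chelating diphosphine at room temperature, a Lewis-acid aldol closure of the enol ether onto the aldehyde would be a disfavoured 5-(enolendo)-exo-trig process, and beta-siloxide elimination is disfavoured because the equatorial C11–O bond is anti, not syn, to the Rh–C10 bond.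

Step 9
Reactants: 13 methyl 7-[(1R,2S,3R)-2-[(benzyloxy)methyl]-3-[(tert-butyldimethylsilyl)oxy]-5-oxocyclopentyl]heptanoate
Product: 14 methyl 7-[(1R,2S,3R,5S)-2-[(benzyloxy)methyl]-3-[(tert-butyldimethylsilyl)oxy]-5-hydroxycyclopentyl]heptanoate
Conditions: LiBH(s-Bu)3, THF, −78 °C; H2O
Reagents that add atoms: none
Why: Bulky trialkylborohydride reduction; hydride should approach C9 from the face opposite the adjacent C8 chain and give the 9-alpha alcohol cis to that chain, as in the reduction of 11-protected E-type prostaglandins to the F-alpha series. The ester and silyl ether are inert at −78 °C and the beta-silyloxy ketone does not eliminate under these conditions.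

Step 10
Reactants: 14 methyl 7-[(1R,2S,3R,5S)-2-[(benzyloxy)methyl]-3-[(tert-butyldimethylsilyl)oxy]-5-hydroxycyclopentyl]heptanoate
Product: 15 methyl 7-[(1R,2S,3R,5S)-2-[(benzyloxy)methyl]-3,5-bis[(tert-butyldimethylsilyl)oxy]cyclopentyl]heptanoate
Conditions: TBSOTf, 2,6-lutidine, CH2Cl2, −78 to 0 °C
Reagents that add atoms: tert-butyldimethylsilyl triflate, CC(C)(C)[Si](C)(C)OS(=O)(=O)C(F)(F)F
Why: Silylation of the hindered secondary alcohol with the silyl triflate, so that only the C13 primary alcohol is oxidised later and both ring oxygens leave together at the end.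

Step 11
Reactants: 15 methyl 7-[(1R,2S,3R,5S)-2-[(benzyloxy)methyl]-3,5-bis[(tert-butyldimethylsilyl)oxy]cyclopentyl]heptanoate
Product: 16 methyl 7-[(1R,2S,3R,5S)-3,5-bis[(tert-butyldimethylsilyl)oxy]-2-(hydroxymethyl)cyclopentyl]heptanoate
Conditions: H2 (1 atm), 10% Pd/C, EtOAc, rt
Reagents that add atoms: none
Why: Hydrogenolysis of the benzyl ether in a neutral solvent; silyl ethers and the ester are stable and the molecule has no olefin at this stage.

Step 12
Reactants: 16 methyl 7-[(1R,2S,3R,5S)-3,5-bis[(tert-butyldimethylsilyl)oxy]-2-(hydroxymethyl)cyclopentyl]heptanoate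
Product: 17 methyl 7-[(1R,2R,3R,5S)-3,5-bis[(tert-butyldimethylsilyl)oxy]-2-formylcyclopentyl]heptanoate
Conditions: Dess–Martin periodinane, pyridine, CH2Cl2, 0 °C to rt
Reagents that add atoms: none
Why: Dess–Martin oxidation of the primary alcohol under buffered, non-basic conditions, so that the beta-silyloxy aldehyde neither eliminates nor epimerises at C12; it is used at once.

Step 13
Reactants: 17 methyl 7-[(1R,2R,3R,5S)-3,5-bis[(tert-butyldimethylsilyl)oxy]-2-formylcyclopentyl]heptanoate; 18 dimethyl (2-oxoheptyl)phosphonate
Product: 19 methyl 7-[(1R,2R,3R,5S)-3,5-bis[(tert-butyldimethylsilyl)oxy]-2-[(1E)-3-oxooct-1-en-1-yl]cyclopentyl]heptanoate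
Conditions: LiCl, i-Pr2NEt, MeCN, rt
Reagents that add atoms: none
Why: Horner–Wadsworth–Emmons olefination with a stabilised beta-keto phosphonate gives the (E)-enone; the LiCl/amine variant is mild enough to avoid beta-elimination of the C11 silyloxy group.

Step 14
Reactants: 19 methyl 7-[(1R,2R,3R,5S)-3,5-bis[(tert-butyldimethylsilyl)oxy]-2-[(1E)-3-oxooct-1-en-1-yl]cyclopentyl]heptanoate
Product: 20 methyl 7-[(1R,2R,3R,5S)-3,5-bis[(tert-butyldimethylsilyl)oxy]-2-[(1E,3S)-3-hydroxyoct-1-en-1-yl]cyclopentyl]heptanoate
Conditions: (R)-2-methyl-CBS-oxazaborolidine [(3aR)-1-methyl-3,3-diphenyltetrahydro-1H,3H-pyrrolo[1,2-c][1,3,2]oxazaborole] (20 mol %), catecholborane, toluene, −78 °C; aqueous work-up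
Reagents that add atoms: none
Why: Corey–Bakshi–Shibata reduction; the (R)-oxazaborolidine binds the enone with the alkenyl group as the large substituent and should deliver hydride to the face that gives the (15S) allylic alcohol, and catecholborane at low temperature favours 1,2- over 1,4-reduction.

Step 15
Reactants: 20 methyl 7-[(1R,2R,3R,5S)-3,5-bis[(tert-butyldimethylsilyl)oxy]-2-[(1E,3S)-3-hydroxyoct-1-en-1-yl]cyclopentyl]heptanoate
Product: 21 prostaglandin F1alpha methyl ester
Conditions: HF·pyridine, THF–pyridine, 0 °C to rt
Reagents that add atoms: none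
Why: Fluoride-mediated cleavage of both secondary silyl ethers under buffered conditions that leave the allylic C15 alcohol and the ester intact.

Step 16
Reactants: 21 prostaglandin F1alpha methyl ester
Product: 22 prostaglandin F1alpha
Conditions: LiOH, THF–MeOH–H2O, rt; then 1 M HCl to pH 4
Reagents that add atoms: lithium hydroxide, [Li+].[OH-]
Why: Saponification of the methyl ester; the F-type triol has no beta-hydroxy ketone and tolerates aqueous base, and careful acidification releases the acid without stressing the allylic alcohol.

## Compound list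

1 | (Z)-but-2-ene-1,4-diol | OC/C=C\CO | starting material
2 | (Z)-4-(benzyloxy)but-2-en-1-ol | OC/C=C\COCc1ccccc1 | intermediate
3 | monomethyl azelate (9-methoxy-9-oxononanoic acid) | COC(=O)CCCCCCCC(=O)O | starting material
4 | 1-[(2Z)-4-(benzyloxy)but-2-en-1-yl] 9-methyl nonanedioate | COC(=O)CCCCCCCC(=O)OC/C=C\COCc1ccccc1 | intermediate
5 | bis(boron enolate) of 4, not isolated: both esters as ketene acetals O-bound to the (4S,5S)-1,3-bis{[3,5-bis(trifluoromethyl)phenyl]sulfonyl}-4,5-diphenyl-1,3,2-diazaborolidin-2-yl group; allylic ester enolate E(O), chain cis to the allyloxy oxygen | COC(OB1N(S(=O)(=O)c2cc(cc(c2)C(F)(F)F)C(F)(F)F)[C@@H](c2ccccc2)[C@H](c2ccccc2)N1S(=O)(=O)c1cc(cc(c1)C(F)(F)F)C(F)(F)F)=CCCCCC/C=C(\OC/C=C\COCc1ccccc1)OB1N(S(=O)(=O)c2cc(cc(c2)C(F)(F)F)C(F)(F)F)[C@@H](c2ccccc2)[C@H](c2ccccc2)N1S(=O)(=O)c1cc(cc(c1)C(F)(F)F)C(F)(F)F | intermediate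
6 | (2R,3S)-3-[(benzyloxy)methyl]-2-(7-methoxy-7-oxoheptyl)pent-4-enoic acid | O=C(O)[C@H](CCCCCCC(=O)OC)[C@@H](COCc1ccccc1)C=C | intermediate
7 | acyl imidazole of 6, not isolated: methyl (8R,9S)-9-[(benzyloxy)methyl]-8-(1H-imidazol-1-ylcarbonyl)undec-10-enoate | O=C(n1ccnc1)[C@H](CCCCCCC(=O)OC)[C@@H](COCc1ccccc1)C=C | intermediate
8 | methyl (8R,9S)-9-[(benzyloxy)methyl]-8-[methoxy(methyl)carbamoyl]undec-10-enoate | CON(C)C(=O)[C@H](CCCCCCC(=O)OC)[C@@H](COCc1ccccc1)C=C | intermediate
9 | methyl (8R,9S)-9-[(benzyloxy)methyl]-8-[methoxy(methyl)carbamoyl]-10-oxoundecanoate | CON(C)C(=O)[C@H](CCCCCCC(=O)OC)[C@@H](COCc1ccccc1)C(C)=O | intermediate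
10 | lithium enolate of 9 at C10=C11, not isolated | CON(C)C(=O)[C@H](CCCCCCC(=O)OC)[C@@H](COCc1ccccc1)C(=C)O[Li] | intermediate
11 | methyl (8R,9S)-9-[(benzyloxy)methyl]-10-[(tert-butyldimethylsilyl)oxy]-8-[methoxy(methyl)carbamoyl]undec-10-enoate | CON(C)C(=O)[C@H](CCCCCCC(=O)OC)[C@@H](COCc1ccccc1)C(=C)O[Si](C)(C)C(C)(C)C | intermediate
12 | methyl (8R,9S)-9-[(benzyloxy)methyl]-10-[(tert-butyldimethylsilyl)oxy]-8-formylundec-10-enoate | O=C[C@H](CCCCCCC(=O)OC)[C@@H](COCc1ccccc1)C(=C)O[Si](C)(C)C(C)(C)C | intermediate
13 | methyl 7-[(1R,2S,3R)-2-[(benzyloxy)methyl]-3-[(tert-butyldimethylsilyl)oxy]-5-oxocyclopentyl]heptanoate | O=C1C[C@@H](O[Si](C)(C)C(C)(C)C)[C@H](COCc2ccccc2)[C@H]1CCCCCCC(=O)OC | intermediate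
14 | methyl 7-[(1R,2S,3R,5S)-2-[(benzyloxy)methyl]-3-[(tert-butyldimethylsilyl)oxy]-5-hydroxycyclopentyl]heptanoate | O(Cc1ccccc1)C[C@@H]1[C@@H](CCCCCCC(=O)OC)[C@@H](O)C[C@H]1O[Si](C)(C)C(C)(C)C | intermediate
15 | methyl 7-[(1R,2S,3R,5S)-2-[(benzyloxy)methyl]-3,5-bis[(tert-butyldimethylsilyl)oxy]cyclopentyl]heptanoate | O(Cc1ccccc1)C[C@@H]1[C@@H](CCCCCCC(=O)OC)[C@@H](O[Si](C)(C)C(C)(C)C)C[C@H]1O[Si](C)(C)C(C)(C)C | intermediate
16 | methyl 7-[(1R,2S,3R,5S)-3,5-bis[(tert-butyldimethylsilyl)oxy]-2-(hydroxymethyl)cyclopentyl]heptanoate | OC[C@@H]1[C@@H](CCCCCCC(=O)OC)[C@@H](O[Si](C)(C)C(C)(C)C)C[C@H]1O[Si](C)(C)C(C)(C)C | intermediate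
17 | methyl 7-[(1R,2R,3R,5S)-3,5-bis[(tert-butyldimethylsilyl)oxy]-2-formylcyclopentyl]heptanoate | O=C[C@@H]1[C@@H](CCCCCCC(=O)OC)[C@@H](O[Si](C)(C)C(C)(C)C)C[C@H]1O[Si](C)(C)C(C)(C)C | intermediate
18 | dimethyl (2-oxoheptyl)phosphonate | CCCCCC(=O)CP(=O)(OC)OC | starting material
19 | methyl 7-[(1R,2R,3R,5S)-3,5-bis[(tert-butyldimethylsilyl)oxy]-2-[(1E)-3-oxooct-1-en-1-yl]cyclopentyl]heptanoate | CCCCCC(=O)/C=C/[C@@H]1[C@@H](CCCCCCC(=O)OC)[C@@H](O[Si](C)(C)C(C)(C)C)C[C@H]1O[Si](C)(C)C(C)(C)C | intermediate
20 | methyl 7-[(1R,2R,3R,5S)-3,5-bis[(tert-butyldimethylsilyl)oxy]-2-[(1E,3S)-3-hydroxyoct-1-en-1-yl]cyclopentyl]heptanoate | CCCCC[C@H](O)/C=C/[C@@H]1[C@@H](CCCCCCC(=O)OC)[C@@H](O[Si](C)(C)C(C)(C)C)C[C@H]1O[Si](C)(C)C(C)(C)C | intermediate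
21 | prostaglandin F1alpha methyl ester, methyl 7-[(1R,2R,3R,5S)-3,5-dihydroxy-2-[(1E,3S)-3-hydroxyoct-1-en-1-yl]cyclopentyl]heptanoate | CCCCC[C@H](O)/C=C/[C@@H]1[C@@H](CCCCCCC(=O)OC)[C@@H](O)C[C@H]1O | intermediate
22 | prostaglandin F1alpha, 7-[(1R,2R,3R,5S)-3,5-dihydroxy-2-[(1E,3S)-3-hydroxyoct-1-en-1-yl]cyclopentyl]heptanoic acid | CCCCC[C@H](O)/C=C/[C@@H]1[C@@H](CCCCCCC(=O)O)[C@@H](O)C[C@H]1O | target

## Step count and risk

Total: 16 steps. Longest linear sequence: 16 steps, from 1 to 22; 3 and 18 enter as purchased fragments.

**Step 8 (key step, proposed new method).** Most likely failures are: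
- loss of carbon monoxide from the acyl rhodium hydride before the electron-rich, hindered enol ether inserts;
- rhodium-hydride-mediated migration of the enol ether double bond towards C12, which would erase that centre;
- insufficient facial discrimination at C11 even when ligand and substrate preferences reinforce each other.

Fallback with known chemistry, from 8 to 13: amide 8 is reduced with Cp2Zr(H)Cl to methyl (8R,9S)-9-[(benzyloxy)methyl]-8-formylundec-10-enoate F1. This plain 4-pentenal is cyclised with [Rh(dppe)]BF4 (dppe = 1,2-bis(diphenylphosphino)ethane), the established substrate class, to methyl 7-[(1R,2S)-2-[(benzyloxy)methyl]-5-oxocyclopentyl]heptanoate F2. Kinetic enolisation towards C10 (LiN(SiMe3)2, Me3SiCl) gives the trimethylsilyl enol ether F3, and Saegusa–Ito oxidation with Pd(OAc)2 gives the enone methyl 7-[(1R,5S)-5-[(benzyloxy)methyl]-2-oxocyclopent-3-en-1-yl]heptanoate F4. Copper-catalysed conjugate borylation with bis(pinacolato)diboron (CuCl, NaOt-Bu, MeOH), anti to the C12 arm, gives the beta-boryl ketone F5. Oxidation with NaBO3 with retention gives methyl 7-[(1R,2S,3R)-2-[(benzyloxy)methyl]-3-hydroxy-5-oxocyclopentyl]heptanoate F6, and silylation (TBSCl, imidazole) returns to 13.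

**Step 3.** The (Z)-allylic boron ketene acetal may rearrange slowly, and facial discrimination by the chiral boron ligand or control of enolate geometry may be incomplete, which would erode the enantiomeric purity or the C8/C12 relationship. The need to enolise both esters also doubles the demand for the chiral reagent.

Fallback by chirality transfer, from 3 to 6: benzyl propargyl ether is lithiated and acylated with N-methoxy-N-methylacetamide to 5-(benzyloxy)pent-3-yn-2-one F7. Asymmetric transfer hydrogenation (RuCl[(S,S)-TsDPEN](p-cymene), i-PrOH; TsDPEN = N-tosyl-1,2-diphenylethylenediamine) gives (2S)-5-(benzyloxy)pent-3-yn-2-ol F8, and semihydrogenation over lead-poisoned Pd/CaCO3 with quinoline gives (2S,3Z)-5-(benzyloxy)pent-3-en-2-ol F9. Esterification with 3 (DCC, DMAP) gives 1-[(2S,3Z)-5-(benzyloxy)pent-3-en-2-yl] 9-methyl nonanedioate F10. LiN(i-Pr)2 (2.3 equiv) and Me3SiCl in THF at −78 °C give the bis(trimethylsilyl ketene acetal) F11, which rearranges on warming through the chair with the carbinol methyl group equatorial. A chair model of that transition state predicts that the (S)-carbinol gives (2R,3S,4E)-3-[(benzyloxy)methyl]-2-(7-methoxy-7-oxoheptyl)hex-4-enoic acid F12. Ethenolysis (ethylene, second-generation Hoveyda–Grubbs catalyst) trims the propenyl group to vinyl and returns to 6.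

**Step 7.** Competing hydrozirconation or cleavage of the silyl enol ether, incomplete discrimination between amide and ester, or epimerisation at C8 during isolation of the alpha-branched aldehyde may occur.

Fallback through a thioester, from 6 to 12: acid 6 is converted (EtSH, DCC, DMAP) into methyl (8R,9S)-9-[(benzyloxy)methyl]-8-[(ethylsulfanyl)carbonyl]undec-10-enoate F13. Wacker oxidation gives the methyl ketone methyl (8R,9S)-9-[(benzyloxy)methyl]-8-[(ethylsulfanyl)carbonyl]-10-oxoundecanoate F14, and kinetic silylation as in step 6 gives the silyl enol ether F15. Fukuyama reduction (Et3SiH, 10% Pd/C, acetone) then gives 12 under neutral conditions that do not touch a methyl ester.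

**Step 14.** Facial selectivity at C15 may be insufficient, because the centre is remote from the ring and rests on the catalyst alone; some 1,4-reduction is also possible.

Fallback with a preformed C15 centre, from 17 to 20: aldehyde 17 is methylenated (Ph3P=CH2) to methyl 7-[(1R,2R,3R,5S)-3,5-bis[(tert-butyldimethylsilyl)oxy]-2-ethenylcyclopentyl]heptanoate F16. Olefin cross-metathesis of F16 with commercial (S)-oct-1-en-3-ol (second-generation Hoveyda–Grubbs catalyst) gives the (E)-allylic alcohol 20 directly.

Further compounds
F1 | step 8 | methyl (8R,9S)-9-[(benzyloxy)methyl]-8-formylundec-10-enoate | O=C[C@H](CCCCCCC(=O)OC)[C@@H](COCc1ccccc1)C=C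
F2 | step 8 | methyl 7-[(1R,2S)-2-[(benzyloxy)methyl]-5-oxocyclopentyl]heptanoate | O=C1CC[C@H](COCc2ccccc2)[C@H]1CCCCCCC(=O)OC
F3 | step 8 | methyl 7-[(1R,5S)-5-[(benzyloxy)methyl]-2-[(trimethylsilyl)oxy]cyclopent-2-en-1-yl]heptanoate | C[Si](C)(C)OC1=CC[C@H](COCc2ccccc2)[C@H]1CCCCCCC(=O)OC
F4 | step 8 | methyl 7-[(1R,5S)-5-[(benzyloxy)methyl]-2-oxocyclopent-3-en-1-yl]heptanoate | O=C1C=C[C@H](COCc2ccccc2)[C@H]1CCCCCCC(=O)OC
F5 | step 8 | methyl 7-[(1R,2S,3R)-2-[(benzyloxy)methyl]-5-oxo-3-(4,4,5,5-tetramethyl-1,3,2-dioxaborolan-2-yl)cyclopentyl]heptanoate | O=C1C[C@@H](B2OC(C)(C)C(C)(C)O2)[C@H](COCc2ccccc2)[C@H]1CCCCCCC(=O)OC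
F6 | step 8 | methyl 7-[(1R,2S,3R)-2-[(benzyloxy)methyl]-3-hydroxy-5-oxocyclopentyl]heptanoate | O=C1C[C@@H](O)[C@H](COCc2ccccc2)[C@H]1CCCCCCC(=O)OC
F7 | step 3 | 5-(benzyloxy)pent-3-yn-2-one | CC(=O)C#CCOCc1ccccc1
F8 | step 3 | (2S)-5-(benzyloxy)pent-3-yn-2-ol | C[C@H](O)C#CCOCc1ccccc1
F9 | step 3 | (2S,3Z)-5-(benzyloxy)pent-3-en-2-ol | C[C@H](O)/C=C\COCc1ccccc1
F10 | step 3 | 1-[(2S,3Z)-5-(benzyloxy)pent-3-en-2-yl] 9-methyl nonanedioate | COC(=O)CCCCCCCC(=O)O[C@@H](C)/C=C\COCc1ccccc1
F11 | step 3 | bis(trimethylsilyl ketene acetal) of F10, allylic ester part E(O) | COC(O[Si](C)(C)C)=CCCCCC/C=C(\O[C@@H](C)/C=C\COCc1ccccc1)O[Si](C)(C)C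
F12 | step 3 | (2R,3S,4E)-3-[(benzyloxy)methyl]-2-(7-methoxy-7-oxoheptyl)hex-4-enoic acid | O=C(O)[C@H](CCCCCCC(=O)OC)[C@@H](COCc1ccccc1)/C=C/C
F13 | step 7 | methyl (8R,9S)-9-[(benzyloxy)methyl]-8-[(ethylsulfanyl)carbonyl]undec-10-enoate | CCSC(=O)[C@H](CCCCCCC(=O)OC)[C@@H](COCc1ccccc1)C=C
F14 | step 7 | methyl (8R,9S)-9-[(benzyloxy)methyl]-8-[(ethylsulfanyl)carbonyl]-10-oxoundecanoate | CCSC(=O)[C@H](CCCCCCC(=O)OC)[C@@H](COCc1ccccc1)C(C)=O
F15 | step 7 | methyl (8R,9S)-9-[(benzyloxy)methyl]-10-[(tert-butyldimethylsilyl)oxy]-8-[(ethylsulfanyl)carbonyl]undec-10-enoate | CCSC(=O)[C@H](CCCCCCC(=O)OC)[C@@H](COCc1ccccc1)C(=C)O[Si](C)(C)C(C)(C)C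
F16 | step 14 | methyl 7-[(1R,2R,3R,5S)-3,5-bis[(tert-butyldimethylsilyl)oxy]-2-ethenylcyclopentyl]heptanoate | C=C[C@@H]1[C@@H](CCCCCCC(=O)OC)[C@@H](O[Si](C)(C)C(C)(C)C)C[C@H]1O[Si](C)(C)C(C)(C)C
A1 | alternative 1 | succinaldehyde | O=CCCC=O
A2 | alternative 1 | cis-fused bicyclic enal lactol, 2-hydroxy-3,3a,6,6a-tetrahydro-2H-cyclopenta[b]furan-5-carbaldehyde (anomers) | O=CC1=C[C@H]2CC(O)O[C@H]2C1
A3 | alternative 2 | dihomo-gamma-linolenic acid, (8Z,11Z,14Z)-icosa-8,11,14-trienoic acid | CCCCC/C=C\C/C=C\C/C=C\CCCCCCC(=O)O
A4 | alternative 2 | prostaglandin G1, the 9,11-endoperoxide 15-hydroperoxide | CCCCC[C@H](OO)/C=C/[C@@H]1[C@@H](CCCCCCC(=O)O)[C@@H]2C[C@H]1OO2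
A5 | alternative 3 | tert-butyl{[(1R,4S)-4-(1-ethoxy-2-iodoethoxy)cyclopent-2-en-1-yl]oxy}dimethylsilane (acetal epimers) | CCOC(CI)O[C@@H]1C=C[C@H](O[Si](C)(C)C(C)(C)C)C1
A6 | alternative 3 | 2-(trimethylsilyl)oct-1-en-3-one | CCCCCC(=O)C(=C)[Si](C)(C)C
A7 | alternative 3 | bicyclic acetal alpha-silyl ketone (acetal and C14 epimers) | CCCCCC(=O)C([Si](C)(C)C)C[C@@H]1[C@H]2CC(OCC)O[C@H]2C[C@H]1O[Si](C)(C)C(C)(C)C
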